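A direct plan would acylate 3,5-dibromoaniline A1 with (methylsulfanyl)acetyl chloride A2 to give the anilide A3. In one flask it would then brominate A3 next to sulfur (NBS), ionise with SnBr4 to the acyl thionium ion A4, close A4 onto the arene to the oxindole A5, and deoxybrominate A5 with POBr3.
- The Friedel–Crafts ring closure (C3–C3a) would be weak: the ring is deactivated by two bromines and an acylated nitrogen, the bond forms beside a bromine, and the NH anilide prefers the amide geometry that holds the cation away from the ortho carbon.
- The late POBr3 deoxybromination at 85 °C would be weak: HBr and a hot phosphorus electrophile meet a thioether and an acid-labile NH 2-bromoindole.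
- The telescoping of three stages without a checkpoint would be weak: all the risk sits in one flask and a failure cannot be located.

**Retrosynthetic overview**
- The pyrrole ring is cut at C2–C3. C2, which in the target carries N1, Br and C3, enters as the carbon of an aryl isocyanide and is raised by Br2 to a carbonimidic dibromide (N=CBr2). C3 with its SMe group is a sulfur-stabilised benzylic carbanion.
- The CH2–SMe unit (C3 and the S-methyl group, both from dimethyl sulfide) is placed ortho to nitrogen at the start by a Gassman [2,3]-sigmatropic shift on 3,5-dibromoaniline, whose two ortho carbons are equivalent.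
- Ring order: the benzene ring is bought with both bromines. The pyrrole ring is the only ring closed, last, at C2–C3 and not at C3–C3a.
- The design needs no electrophilic attack on the deactivated arene, no oxindole, no POBr3 and no bromination of an indole. The C2–Br bond exists before the ring does.

Key step: step 4

Remark: acetic formic anhydride is made from formic acid and acetic anhydride just before use, and LiTMP is taken as the purchased reagent.

Step 1
Reactants: 1 3,5-dibromoaniline; 2 dimethyl sulfide
Product: 4 3,5-dibromo-2-[(methylsulfanyl)methyl]aniline, via azasulfonium chloride 3 (not isolated)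
Conditions: NCS (1.05 equiv), Me2S (1.5 equiv), CH2Cl2, −20 °C; then 1, −20 °C, 2 h; Et3N (1.5 equiv), −20 °C → reflux, 12 h
Reagents that add atoms: none
Why: Gassman ortho-alkylation of an aniline, in which the NCS–Me2S adduct S-aminates nitrogen to the azasulfonium salt 3, Et3N forms the S-methylide, and a [2,3]-sigmatropic (Sommelet–Hauser) shift delivers CH2SMe to the ortho carbon without electrophilic attack on the deactivated ring; both ortho positions of 1 are equivalent, so one isomer should result after rearomatisation, and no stereocentre is formed.

Step 2
Reactants: 4 3,5-dibromo-2-[(methylsulfanyl)methyl]aniline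
Product: 5 N-{3,5-dibromo-2-[(methylsulfanyl)methyl]phenyl}formamide
Conditions: HCO2H/Ac2O (premixed, 3 equiv), THF, 0 °C → rt, 3 h
Reagents that add atoms: acetic formic anhydride (from formic acid and acetic anhydride), CC(=O)OC=O
Why: N-formylation with a mixed anhydride, which is reactive enough for the weakly basic ortho-substituted aniline and transfers formyl in preference to acetyl, leaves the sulfide and the aryl bromides untouched and brings in the carbon that becomes C2.

Step 3
Reactants: 5 N-{3,5-dibromo-2-[(methylsulfanyl)methyl]phenyl}formamide
Product: 6 1,5-dibromo-3-isocyano-2-[(methylsulfanyl)methyl]benzene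
Conditions: POCl3 (1.2 equiv), Et3N (4 equiv), CH2Cl2, −10 → 0 °C, 1 h; cold aq Na2CO3
Reagents that add atoms: none
Why: Dehydration of an N-arylformamide to the isocyanide (Ugi method) by O-phosphorylation and double loss of HX to the amine base, under conditions that are basic throughout, so that the sulfide, the aryl bromides and the acid-sensitive isocyanide should survive.

Step 4
Reactants: 6 1,5-dibromo-3-isocyano-2-[(methylsulfanyl)methyl]benzene
Product: 9 2,4,6-tribromo-3-(methylsulfanyl)-1H-indole, via carbonimidic dibromide 7 (not isolated), via 2-bromo-3H-indole 8 (not isolated)
Conditions: Br2 (1.0 equiv), THF, −78 °C, 15 min; lithium 2,2,6,6-tetramethylpiperidide (LiTMP, 2.1 equiv), −78 → −20 °C, 1 h; aq NH4Cl, in the dark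
Reagents that add atoms: bromine (Br2), BrBr
Why: Proposed new method: Br2 adds to the divalent isocyanide carbon of 6 (α-addition) to give the carbonimidic dibromide 7, so that C2 carries N1 and its bromine before any ring exists; LiTMP then removes a benzylic proton, made acidic by sulfur, by the ortho and para bromines and by the ortho N=CBr2 group, the carbanion attacks the imidoyl carbon, bromide leaves, and the 3H-indole 8 is deprotonated at C3 by the second equivalent of base to the aromatic lithium indolide, which is protonated on nitrogen at work-up. The closest known reaction types are the Ito–Saegusa indole synthesis (closure of an ortho-lithiomethylphenyl isocyanide), the addition–elimination of heteroatom and stabilised carbon nucleophiles at carbonimidic dihalides, and the 5-endo-trig closures of carbanions onto 1,1-difluoroalkenes. The pyrrole ring is closed at C2–C3 in a formally 5-endo-trig mode, which is accessible here because the benzylic anion, the arene bond C3a–C7a and C=N form a 2-azapentadienyl anion that can close as a six-electron 1,5-electrocyclisation and because the adduct loses bromide irreversibly; if sulfur adds first to the imidoyl carbon, the ylide of the cyclic sulfonium salt should reach the same indole by a 1,2-shift of the imidoyl carbon from sulfur to carbon. The stereocentre at C3 of 8 is transient and ends trigonal, so nothing has to be controlled. The step needs chemoselectivity for the benzylic C–H over the aryl C–H between the two bromines (the future C5–H) and over attack of base or bromine at other sites: the α-thio benzylic proton is the most acidic one, LiTMP is too hindered to add to N=CBr2, lithium amides do not exchange with aryl bromides at −78 °C, and the irreversible α-addition to the isocyanide drains the reversible bromine–sulfide adduct.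

**Compound list**
1 | 3,5-dibromoaniline | Nc1cc(Br)cc(Br)c1 | starting material
2 | dimethyl sulfide | CSC | starting material
3 | (3,5-dibromoanilino)dimethylsulfonium chloride (azasulfonium salt) | C[S+](C)Nc1cc(Br)cc(Br)c1.[Cl-] | intermediate
4 | 3,5-dibromo-2-[(methylsulfanyl)methyl]aniline | CSCc1c(N)cc(Br)cc1Br | intermediate
5 | N-{3,5-dibromo-2-[(methylsulfanyl)methyl]phenyl}formamide | CSCc1c(NC=O)cc(Br)cc1Br | intermediate
6 | 1,5-dibromo-3-isocyano-2-[(methylsulfanyl)methyl]benzene | CSCc1c([N+]#[C-])cc(Br)cc1Br | intermediate
7 | N-{3,5-dibromo-2-[(methylsulfanyl)methyl]phenyl}carbonimidic dibromide | CSCc1c(N=C(Br)Br)cc(Br)cc1Br | intermediate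
8 | 2,4,6-tribromo-3-(methylsulfanyl)-3H-indole (racemic, C3 labile) | CSC1C(Br)=Nc2cc(Br)cc(Br)c12 | intermediate
9 | 2,4,6-tribromo-3-(methylsulfanyl)-1H-indole (achiral) | CSc1c(Br)[nH]c2cc(Br)cc(Br)c12 | target

**Totals**
Total step count: 4. Longest linear sequence: 4 steps (1 → 4 → 5 → 6 → 9).

**Steps most likely to fail**

Step 4 (proposed new method). Several processes may go wrong:
- Bromine may be held on sulfur and the bromosulfonium ion may fragment at the benzylic C–S bond.
- Sulfur may add to the imidoyl carbon and bromide may then remove the S-methyl group.
- The base may metalate the aryl C–H between the two bromines, with aryne formation or halogen migration.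
- The base may attack a bromine of N=CBr2 and return the isocyanide.

The fallback uses known chemistry, sets out from 6 and comes back at 9. An Ito–Saegusa cyclisation with lithium diisopropylamide (2.2 equiv, THF, −78 °C → rt) should close the benzylic anion onto the isocyanide carbon (5-endo-dig) and give, after proton shift and work-up, 4,6-dibromo-3-(methylsulfanyl)-1H-indole F1. Bromination of F1 at the free C2 position with NBS (1.0 equiv, THF, −78 → 0 °C), the usual course for a 3-substituted indole, should then give 9.

Step 1. The S-amination of the weakly nucleophilic dibromoaniline may be slower than the decay of the chlorosulfonium reagent. The sulfilimine may fail to rearrange onto the ortho carbon next to the bromine-bearing carbon, or 4 may be alkylated a second time at its other ortho position. The fallback leaves 1 and 2 aside, sets out from purchased 1,5-dibromo-2-methyl-3-nitrobenzene F2 and comes back at 4. Radical benzylic bromination (NBS, AIBN, PhCF3, reflux) should give 1,5-dibromo-2-(bromomethyl)-3-nitrobenzene F3. Substitution with sodium methanethiolate (THF/MeOH, 0 °C) should give 1,5-dibromo-2-[(methylsulfanyl)methyl]-3-nitrobenzene F4. The ring bromines are meta to the nitro group and should not be displaced. Reduction of the nitro group with Fe powder in AcOH/EtOH at 70 °C, which spares aryl bromides and the sulfide, should give 4.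

Step 3. Dehydration may stay incomplete, or the isocyanide may be hydrated back to 5 or add HCl if the work-up turns acidic. The fallback sets out from 4, bypasses 5 and comes back at 6. The Hofmann carbylamine reaction (CHCl3, 50% aq NaOH, benzyltriethylammonium chloride, CH2Cl2, 40 °C) should convert the primary amine directly into the isocyanide through dichlorocarbene, under basic conditions only. This fallback makes no new compound and is entered below as F0 with no structure.

**Further compounds**
F1 | step 4 | 4,6-dibromo-3-(methylsulfanyl)-1H-indole | CSc1c[nH]c2cc(Br)cc(Br)c12
F2 | step 1 | 1,5-dibromo-2-methyl-3-nitrobenzene | Cc1c(Br)cc(Br)cc1[N+](=O)[O-]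
F3 | step 1 | 1,5-dibromo-2-(bromomethyl)-3-nitrobenzene | BrCc1c(Br)cc(Br)cc1[N+](=O)[O-]
F4 | step 1 | 1,5-dibromo-2-[(methylsulfanyl)methyl]-3-nitrobenzene | CSCc1c(Br)cc(Br)cc1[N+](=O)[O-]
F0 | step 3 | none | none
A1 | direct plan | 3,5-dibromoaniline | Nc1cc(Br)cc(Br)c1
A2 | direct plan | (methylsulfanyl)acetyl chloride | CSCC(=O)Cl
A3 | direct plan | N-(3,5-dibromophenyl)-2-(methylsulfanyl)acetamide | CSCC(=O)Nc1cc(Br)cc(Br)c1
A4 | direct plan | [2-(3,5-dibromoanilino)-2-oxoethylidene](methyl)sulfonium bromide | C[S+]=CC(=O)Nc1cc(Br)cc(Br)c1.[Br-]
A5 | direct plan | 4,6-dibromo-3-(methylsulfanyl)-1,3-dihydro-2H-indol-2-one (racemic) | CSC1C(=O)Nc2cc(Br)cc(Br)c12
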